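Watch the substrate, not the target.

| flask | substrate | reagent | free catalyst | remark | time |
|---|---|---|---|---|---|
| ash | 1 M | 1.1 M | 32 mM | run made earlier |  |
| oak | 1 M | 1.1 M | 82 mM | run made earlier |  |
| alder | 0.55 M | 1.1 M | 100 mM | run made earlier |  |
| Friday's | 1.0 M | 1.10 M | 100 mM |  | 10 h |
| Monday's | 0.25 M | 1.10 M | 60 mM |  | 10 h |

| run | time / h | target / % | substrate / % |
|---|---|---|---|
| ash | 0.500 | 0 | 99.8 |
| ash | 1.00 | 0 | 99.7 |
| ash | 1.50 | 0.4 | 98.8 |
| ash | 2.50 | 1.0 | 97.9 |
| ash | 4.00 | 2.9 | 95.3 |
| ash | 8.00 | 7.1 | 92.1 |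
| oak | 1.33 | 1.0 | 97.8 |
| oak | 2.50 | 4.4 | 95.5 |
| oak | 4.00 | 8.0 | 90.5 |
| oak | 5.00 | 10.3 | 88.8 |
| oak | 6.00 | 11.3 | 86.5 |
| oak | 8.00 | 16.1 | 81.6 |
| alder | 0.667 | 1.0 | 97.8 |
| alder | 2.00 | 5.6 | 93.6 |
| alder | 3.00 | 8.6 | 89.4 |
| alder | 5.00 | 19.1 | 79.1 |
| alder | 8.00 | 29.8 | 65.3 |

(each reading ± 0.5 percentage points)

- which of the two ends with the higher amount of target, in percent of the substrate charged ("neither" if they lie within 2 percentage points) (Friday's / Monday's / neither)
- target at the end, in percent of the substrate charged, Friday's
- target at the end, in percent of the substrate charged, Monday's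



At the last readings the substrate lost exceeds the target gained, with a gap of 2.3 percentage points of the charge in oak and a wider one, 4.9 points, in alder. So we count the catalyst's work by substrate lost. Ash shows 0 % target at 1.00 h, so we allow a lag of 1.00 h. The turnover time τ (the inverse of the turnover frequency) is the time after the lag, times the catalyst, over the substrate lost. The last readings give 2.84 h for ash and 3.12 h for oak, close together although their catalyst differs, and 3.67 h for alder, which holds less substrate.

We write τ as a fixed part plus a part that grows as the mean substrate S falls: τ = w + g·(charge of oak)/S. Oak, with S = 0.908 M, and alder, with S = 0.455 M, give g = 0.499 h and w = 2.57 h.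

Friday's has 9.00 h of working time. With S near its charge, τ = 3.15 h, so it loses 0.285 M. Taking off alder's gap leaves 23.6 % target.

For Monday's, the turnover time at its substrate charge is 4.57 h, which gives a first loss of 0.118 M. That is 47.3 % of the charge, so S falls well below the charge, and this is the weak link. We put the mean S = 0.191 M back in: τ becomes 5.18 h, the loss 0.104 M, and the target 36.8 %. We commit to Monday's.

The forecast gives 24 % for Friday's and 39 % for Monday's, so Monday's, and in its words “The lower charge wins in percent terms.”

The flasks give 22.0 % for Friday's and 38.9 % for Monday's, so Monday's ends higher.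

    reagent + free catalyst → catalyst intermediate A (k = 5.10 × 10⁻⁴ M⁻¹ s⁻¹)
    catalyst intermediate A → by-product + catalyst intermediate B (k = 1.30 × 10⁻⁴ s⁻¹)
    substrate + catalyst intermediate B → catalyst intermediate C (k = 8.17 × 10⁻⁴ M⁻¹ s⁻¹)
    catalyst intermediate C → catalyst intermediate D (k = 0.0150 s⁻¹)
    catalyst intermediate D ⇌ free catalyst + target (K = 1.40 M, k = 0.00137 s⁻¹)
    target + by-product → side product (k = 6.33 × 10⁻⁵ M⁻¹ s⁻¹)

The same reckoning serves the neighbour of Monday's charged with 0.10 M of free catalyst. It starts from the same 4.57 h, which gives a first loss of 0.197 M. Putting the mean substrate back in raises τ to 5.87 h, and the loss becomes 0.153 M. We therefore expect 38.6 % substrate left and 56.5 % target. That flask ends with 34.8 % substrate and 54.4 % target.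

The earlier runs and the new flask come from a simulation with made-up constants, noise included.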